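**Retrosynthetic overview**
1. Feature: ring B (C5–C6–C7–C8–C9–C10) is cis-fused to ring A (C10–C1–C2(=O)–C3–C4–C5), with the C5 methyl and H-10 cis and the C9 oxygen trans to H-10. This is the endo-adduct pattern of a 1-oxygenated butadiene (C6–C9) on the methyl-bearing alkene (C5, C10) of 2-methoxy-5-methylbenzoquinone, whose OMe carbon is C2.
2. Late stage: C9 senecioate and C8 tiglate ⇐ O8/O9 differentiated as 8-OH/9-OPMB ⇐ trans-diaxial opening at C7 (isopropenyl) of the 7α,8α-epoxide ⇐ 9α-OH-directed epoxidation of C7=C8.
3. Ring A: 4β-methyl ⇐ methylcuprate on the 3-en-2-one ⇐ adduct, by hydride reduction, hydrolysis–elimination and C1 deoxygenation.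
4. Ring order: ring A is the quinone ring; ring B is closed in the Diels–Alder step (C5–C6 and C9–C10); the diene comes from crotonaldehyde.

Key step: step 2

Convention: eremophilane numbering as above; β is the face of the C5 methyl, α the opposite face. The target is (4S,5R,7R,8R,9S,10S).
Assumption 1: the (R)-BINOL-derived titanium catalyst is taken to deliver the diene to the face of the quinone that leads to 4; if the sense of induction is the opposite, the (S)-ligand is used with no other change.
Assumption 2: the carbinol configurations at C1 and C4 in 5–7 are drawn as expected for hydride delivery from the convex β-face; both centres are destroyed later, so their epimers converge.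

Step 1
Reactants: 1 crotonaldehyde
Product: 2 (E)-1-(tert-butyldimethylsilyloxy)buta-1,3-diene
Conditions: TBSOTf, Et3N, Et2O, 0 °C → rt; distillation
Reagents that add atoms: tert-butyldimethylsilyl trifluoromethanesulfonate, CC(C)(C)[Si](C)(C)OS(=O)(=O)C(F)(F)F
Why: Vinylogous silyl enol ether formation, in which triethylamine removes a γ-proton of the silyl-activated enal and O-silylation gives the conjugated dienol ether, the extended (E)-isomer being favoured (any Z-isomer is unreactive in step 2).

Step 2
Reactants: 3 2-methoxy-5-methyl-1,4-benzoquinone; 2 (E)-1-(tert-butyldimethylsilyloxy)buta-1,3-diene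
Product: 4 cis-fused adduct 9α-(tert-butyldimethylsilyloxy)-2-methoxy-5β-methyl-10β-H-octala-2,7-diene-1,4-dione
Conditions: (R)-BINOL–TiCl2 (from (R)-BINOL and TiCl2(OiPr)2, 20 mol%), toluene, –40 → –10 °C
Reagents that add atoms: none
Why: This is a concerted, asynchronous Lewis-acid-catalysed [4π+2π] cycloaddition in which titanium chelates the C1 carbonyl and the methoxy oxygen of 3; the closest known reaction type is the BINOL–Ti quinone Diels–Alder reaction with 1-oxygenated butadienes, and the same addition is known thermally. Ring B is closed in the cycloaddition itself, C5–C6 and C9–C10 forming suprafacially on both partners onto the existing ring A. C5 and C10 come out cis (β-methyl, β-hydrogen) because the geometry of the ring alkene is retained, and the C9 oxygen comes out α (trans to H-10) from the endo transition state, in which the diene lies under the dione ring and the (E)-silyloxy group points outward. Site selectivity follows from the methoxy-bearing alkene being a deactivated vinylogous ester, and regioselectivity from the chelated C1 carbonyl making C5 the electrophilic β-carbon, which pairs with the unsubstituted, most nucleophilic diene terminus. The absolute configuration is set by the C2-symmetric BINOL ligand on the chelated titanium, which shields one face of the C5=C10 alkene, so the step needs site, regio, endo and facial selectivity together.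

Step 3
Reactants: 4 Diels–Alder adduct
Product: 6 1α-hydroxy-9α-(tert-butyldimethylsilyloxy)-5β-methyl-10β-H-octala-3,7-dien-2-one (ketol), via enol-ether diol 5 (not isolated)
Conditions: LiAlH4, THF, –78 → 0 °C; then 1 M HCl, THF, 0 °C
Reagents that add atoms: water, O
Why: LiAlH4 1,2-reduction of both carbonyls is followed by acid ionisation of the C4 carbinol (vinylogous to the enol ether), water capture at C2 and loss of methanol (Stork–Danheiser-type hydrolysis–transposition), which should give the 3-en-2-one with the C1 carbinol retained, without base that could epimerise C10 or eliminate the C9 silyloxy group.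

Step 4
Reactants: 6 ketol
Product: 7 1α-acetoxy-9α-(tert-butyldimethylsilyloxy)-5β-methyl-10β-H-octala-3,7-dien-2-one
Conditions: Ac2O, pyridine, DMAP (cat.), CH2Cl2, 0 °C → rt
Reagents that add atoms: acetic anhydride, CC(=O)OC(C)=O
Why: DMAP-catalysed acetylation turns the C1 hydroxyl into a leaving group for reductive removal and creates no new stereocentre.

Step 5
Reactants: 7 α-acetoxy enone
Product: 8 9α-(tert-butyldimethylsilyloxy)-5β-methyl-10β-H-octala-3,7-dien-2-one
Conditions: SmI2, THF–MeOH, –78 °C
Reagents that add atoms: none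
Why: SmI2 reductive cleavage of an α-acyloxy ketone, in which two electron transfers expel acetate and methanol protonates the resulting dienolate at C1 to return the conjugated enone; the C9 silyl ether is not β to the enolate carbon and cannot be eliminated.

Step 6
Reactants: 8 enone
Product: 10 9α-(tert-butyldimethylsilyloxy)-4β,5β-dimethyl-10β-H-octal-7-en-2-one, via trimethylsilyl enol ether 9 (not isolated)
Conditions: Me2CuLi (MeLi, CuI), TMSCl, Et2O–THF, –78 → –30 °C; then 1 M HCl, THF, 0 °C
Reagents that add atoms: lithium dimethylcuprate, [Li+].C[Cu-]C (from methyllithium, C[Li], and copper(I) iodide, [Cu]I); chlorotrimethylsilane, C[Si](C)(C)Cl (atoms remain only in 9)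
Why: TMSCl-accelerated Gilman cuprate 1,4-addition, in which the favoured cis-decalin conformer (C9 OTBS pseudo-equatorial, C5–C6 bond axial on ring A) is attacked axially at C4 from the convex β-face, anti to C6 and away from ring B, so the new methyl should be cis to the C5 methyl, and brief acid hydrolysis of the silyl enol ether gives the ketone.

Step 7
Reactants: 10 ketone
Product: 11 2,2-ethylenedioxy ketal of 10
Conditions: (TMSOCH2)2, TMSOTf (cat.), CH2Cl2, –78 → –20 °C; pyridine quench
Reagents that add atoms: 1,2-bis(trimethylsilyloxy)ethane, C[Si](C)(C)OCCO[Si](C)(C)C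
Why: Noyori ketalisation protects the C2 ketone against the Grignard reagent of step 11 and the peracid of step 9 under aprotic conditions that leave the allylic TBS ether intact.

Step 8
Reactants: 11 ketal silyl ether
Product: 12 2,2-ethylenedioxy-4β,5β-dimethyl-10β-H-octal-7-en-9α-ol
Conditions: TBAF, THF, rt
Reagents that add atoms: none
Why: Fluoride desilylation frees the allylic C9 alcohol needed to direct the epoxidation and touches no stereocentre.

Step 9
Reactants: 12 allylic alcohol
Product: 13 7α,8α-epoxy-2,2-ethylenedioxy-4β,5β-dimethyl-10β-H-decalin-9α-ol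
Conditions: mCPBA, NaHCO3, CH2Cl2, 0 °C
Reagents that add atoms: 3-chloroperbenzoic acid, OOC(=O)c1cccc(Cl)c1
Why: Henbest hydroxyl-directed epoxidation, in which hydrogen bonding of the pseudo-equatorial 9α-OH to the peracid delivers oxygen to the α-face of C7=C8, cis to the hydroxyl, which sets C7 and C8.

Step 10
Reactants: 13 epoxy alcohol
Product: 14 7α,8α-epoxy-2,2-ethylenedioxy-9α-(4-methoxybenzyloxy)-4β,5β-dimethyl-10β-H-decalin
Conditions: NaH, PMBCl, Bu4NI (cat.), THF–DMF, 0 °C → rt
Reagents that add atoms: 4-methoxybenzyl chloride, COc1ccc(CCl)cc1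
Why: Williamson etherification, safe here because a ring cis-epoxy alkoxide cannot reach the backside of C8 for Payne rearrangement; the ether removes alkoxide-directed attack at C8 in step 11 and later distinguishes O9 from O8.

Step 11
Reactants: 14 epoxide PMB ether; 15 isopropenylmagnesium bromide
Product: 16 2,2-ethylenedioxy-7β-isopropenyl-9α-(4-methoxybenzyloxy)-4β,5β-dimethyl-10β-H-decalin-8α-ol
Conditions: 15 (3 equiv), CuI (20 mol%), THF, –30 → 0 °C; aqueous work-up
Reagents that add atoms: none
Why: Copper-catalysed Grignard SN2 opening under trans-diaxial (Fürst–Plattner) control, in which the conformer with the C9 ether equatorial offers the axial trajectory at C7 from the β-face while C8 is deactivated by the adjacent C9 oxygen, so inversion at C7 should give 7β-isopropenyl and leave the 8α-oxygen as the free hydroxyl (analogous to 2β-attack on 2α,3α-epoxy steroids syn to the angular methyl).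

Step 12
Reactants: 16 C8 alcohol; 17 tigloyl chloride ((E)-2-methylbut-2-enoyl chloride)
Product: 18 8α-tigloyloxy-9α-(4-methoxybenzyloxy) ketal (2,2-ethylenedioxy-7β-isopropenyl-4β,5β-dimethyl-10β-H-decalin)
Conditions: pyridine, DMAP, CH2Cl2, 0 °C → rt
Reagents that add atoms: none
Why: DMAP-catalysed acylation of the only free hydroxyl with the acid chloride in pyridine (no trialkylamine, to avoid vinylketene formation and deconjugation), with the stable (E)-geometry of the tiglate retained.

Step 13
Reactants: 18 tiglate PMB ether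
Product: 19 8α-tigloyloxy-9α-hydroxy ketal (2,2-ethylenedioxy-7β-isopropenyl-4β,5β-dimethyl-10β-H-decalin)
Conditions: DDQ, CH2Cl2–pH 7 buffer, 0 °C → rt
Reagents that add atoms: none
Why: Oxidative PMB cleavage by DDQ (benzylic hydride abstraction, then hydrolysis of the oxocarbenium ion) under buffered neutral conditions, which avoids O8→O9 acyl migration and leaves the alkenes, the ester and the ketal untouched.

Step 14
Reactants: 19 C9 alcohol; 20 senecioyl chloride (3-methylbut-2-enoyl chloride)
Product: 21 8α-tigloyloxy-9α-senecioyloxy ketal (2,2-ethylenedioxy-7β-isopropenyl-4β,5β-dimethyl-10β-H-decalin)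
Conditions: pyridine, DMAP, CH2Cl2, 0 → 40 °C
Reagents that add atoms: none
Why: DMAP-catalysed acylation of the hindered 9α-hydroxyl; the tiglate already sits on the less hindered O8, its thermodynamically preferred position, so acyl migration is not driven, and the weak base avoids isomerisation to the β,γ-unsaturated ester.

Step 15
Reactants: 21 diester ketal
Product: 22 target, (4S,5R,7R,8R,9S,10S)-8-[(E)-2-methylbut-2-enoyloxy]-9-(3-methylbut-2-enoyloxy)eremophil-11-en-2-one
Conditions: 1 M HCl, THF, rt
Reagents that add atoms: water, O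
Why: Mild aqueous acid hydrolysis of the dioxolane releases the C2 ketone, which is flanked by two CH2 groups so that nothing can epimerise, while the enoate esters and the 1,1-disubstituted alkene tolerate the conditions.

**Compound list**
1 | crotonaldehyde, (E)-but-2-enal | C/C=C/C=O | starting material
2 | (E)-1-(tert-butyldimethylsilyloxy)buta-1,3-diene | C=C/C=C/O[Si](C)(C)C(C)(C)C | intermediate
3 | 2-methoxy-5-methyl-1,4-benzoquinone | COC1=CC(=O)C(C)=CC1=O | starting material
4 | cis-fused adduct, 9α-OTBS, 2-OMe, 5β-Me, 10β-H, octala-2,7-diene-1,4-dione | C1=C[C@@H](O[Si](C)(C)C(C)(C)C)[C@H]2C(=O)C(OC)=CC(=O)[C@@]2(C)C1 | intermediate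
5 | 1α,4α-diol of 4 (2-methoxy-2,7-diene), not isolated | C1=C[C@@H](O[Si](C)(C)C(C)(C)C)[C@H]2[C@@H](O)C(OC)=C[C@@H](O)[C@@]2(C)C1 | intermediate
6 | 1α-hydroxy-9α-OTBS-5β-methyl-10β-H-octala-3,7-dien-2-one | C1=C[C@@H](O[Si](C)(C)C(C)(C)C)[C@H]2[C@@H](O)C(=O)C=C[C@@]2(C)C1 | intermediate
7 | 1α-acetoxy-9α-OTBS-5β-methyl-10β-H-octala-3,7-dien-2-one | C1=C[C@@H](O[Si](C)(C)C(C)(C)C)[C@H]2[C@@H](OC(C)=O)C(=O)C=C[C@@]2(C)C1 | intermediate
8 | 9α-OTBS-5β-methyl-10β-H-octala-3,7-dien-2-one | C1=C[C@@H](O[Si](C)(C)C(C)(C)C)[C@H]2CC(=O)C=C[C@@]2(C)C1 | intermediate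
9 | 2-(trimethylsilyloxy)-9α-OTBS-4β,5β-dimethyl-10β-H-octala-2,7-diene, not isolated | C1=C[C@@H](O[Si](C)(C)C(C)(C)C)[C@H]2CC(O[Si](C)(C)C)=C[C@H](C)[C@@]2(C)C1 | intermediate
10 | 9α-OTBS-4β,5β-dimethyl-10β-H-octal-7-en-2-one | C1=C[C@@H](O[Si](C)(C)C(C)(C)C)[C@H]2CC(=O)C[C@H](C)[C@@]2(C)C1 | intermediate
11 | 2,2-ethylenedioxy ketal of 10 | C1=C[C@@H](O[Si](C)(C)C(C)(C)C)[C@H]2CC3(OCCO3)C[C@H](C)[C@@]2(C)C1 | intermediate
12 | 2,2-ethylenedioxy-4β,5β-dimethyl-10β-H-octal-7-en-9α-ol | C1=C[C@@H](O)[C@H]2CC3(OCCO3)C[C@H](C)[C@@]2(C)C1 | intermediate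
13 | 7α,8α-epoxy-2,2-ethylenedioxy-4β,5β-dimethyl-10β-H-decalin-9α-ol | O1[C@@H]2C[C@]3(C)[C@@H](C)CC4(OCCO4)C[C@@H]3[C@H](O)[C@H]12 | intermediate
14 | 9α-PMB ether of 13 | O1[C@@H]2C[C@]3(C)[C@@H](C)CC4(OCCO4)C[C@@H]3[C@H](OCc5ccc(OC)cc5)[C@H]12 | intermediate
15 | isopropenylmagnesium bromide | C=C(C)[Mg]Br | starting material
16 | 2,2-ethylenedioxy-7β-isopropenyl-9α-OPMB-4β,5β-dimethyl-10β-H-decalin-8α-ol | C=C(C)[C@H]1C[C@@]2(C)[C@H](CC3(OCCO3)C[C@@H]2C)[C@H](OCc4ccc(OC)cc4)[C@@H]1O | intermediate
17 | tigloyl chloride, (E)-2-methylbut-2-enoyl chloride | ClC(=O)/C(C)=C/C | starting material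
18 | 8α-tiglate of 16 | C=C(C)[C@H]1C[C@@]2(C)[C@H](CC3(OCCO3)C[C@@H]2C)[C@H](OCc4ccc(OC)cc4)[C@@H]1OC(=O)/C(C)=C/C | intermediate
19 | 8α-tigloyloxy-9α-hydroxy ketal | C=C(C)[C@H]1C[C@@]2(C)[C@H](CC3(OCCO3)C[C@@H]2C)[C@H](O)[C@@H]1OC(=O)/C(C)=C/C | intermediate
20 | senecioyl chloride, 3-methylbut-2-enoyl chloride | CC(C)=CC(=O)Cl | starting material
21 | 8α-tigloyloxy-9α-senecioyloxy ketal | C=C(C)[C@H]1C[C@@]2(C)[C@H](CC3(OCCO3)C[C@@H]2C)[C@H](OC(=O)C=C(C)C)[C@@H]1OC(=O)/C(C)=C/C | intermediate
22 | target, CNP0181050.1 | C=C(C)[C@H]1C[C@@]2(C)[C@H](CC(=O)C[C@@H]2C)[C@H](OC(=O)C=C(C)C)[C@@H]1OC(=O)/C(C)=C/C | target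

**Step count**
Total: 15 steps. Longest linear sequence: 15 steps (1 → 22); the quinone 3 enters at step 2.

**Steps most likely to fail**

Step 2. The chiral titanium complex may discriminate poorly between the two faces of the C5=C10 alkene, or may degrade the acid-sensitive silyloxydiene before cycloaddition. The fallback sets out from 2 and 3 and replaces catalyst control by resolution. The cycloaddition is run thermally without catalyst (toluene, 60–80 °C), where site, regio and endo selectivity are intrinsic; this gives 4 together with the antipodal adduct F1. The racemate is taken through step 3, which forms the antipodal diol F2 (not isolated) and the antipodal ketol F3 beside 5 and 6. In place of step 4 the racemic ketol is esterified with (S)-O-methylmandelic acid (DCC, DMAP, CH2Cl2) to give the mandelate of 6, ester F4, and the diastereomeric mandelate of the antipode, ester F5, which are separated by chromatography. F4 is an α-acyloxy ketone and, under the conditions of step 5 (SmI2, THF–MeOH, –78 °C), loses the auxiliary acid to give 8, where the route is rejoined.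

Step 11. The nucleophile must enter C7 axially, syn to the axial C5 methyl, so the opening may be slow, may leak to C8, or may be overtaken by halohydrin formation from magnesium bromide. The fallback sets out from 14 and uses a slim, rod-shaped C2 nucleophile. Lithium acetylide–ethylenediamine in DMSO at rt should open the epoxide trans-diaxially to the 7β-ethynyl-8α-ol, alkynol F6. Negishi carboalumination (Me3Al, Cp2ZrCl2 cat., CH2Cl2) followed by aqueous protonolysis then converts C≡CH into C(CH3)=CH2 and returns the route at 16.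

Step 6. Methyl delivery may occur on the α-face of C4 (reaction through the other cis-decalin conformer), giving the wrong C4 epimer or a mixture.

**Further compounds**
F1 | step 2 | antipode of adduct 4 | C1=C[C@H](O[Si](C)(C)C(C)(C)C)[C@@H]2C(=O)C(OC)=CC(=O)[C@]2(C)C1
F2 | step 2 | antipode of diol 5 (not isolated) | C1=C[C@H](O[Si](C)(C)C(C)(C)C)[C@@H]2[C@H](O)C(OC)=C[C@H](O)[C@]2(C)C1
F3 | step 2 | antipode of ketol 6 | C1=C[C@H](O[Si](C)(C)C(C)(C)C)[C@@H]2[C@H](O)C(=O)C=C[C@]2(C)C1
F4 | step 2 | (S)-O-methylmandelate of ketol 6 | C1=C[C@@H](O[Si](C)(C)C(C)(C)C)[C@H]2[C@@H](OC(=O)[C@@H](OC)c3ccccc3)C(=O)C=C[C@@]2(C)C1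
F5 | step 2 | (S)-O-methylmandelate of antipodal ketol F3 | C1=C[C@H](O[Si](C)(C)C(C)(C)C)[C@@H]2[C@H](OC(=O)[C@@H](OC)c3ccccc3)C(=O)C=C[C@]2(C)C1
F6 | step 11 | 2,2-ethylenedioxy-7β-ethynyl-9α-OPMB-4β,5β-dimethyl-10β-H-decalin-8α-ol | C#C[C@H]1C[C@@]2(C)[C@H](CC3(OCCO3)C[C@@H]2C)[C@H](OCc4ccc(OC)cc4)[C@@H]1O
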